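One constant I read from your red and grey runs was K, the [L] at which Z works at half its top speed (the half-saturation constant). You asked for a quick number on teal, and I came to it by way of those two runs. The first readings of the red and grey runs stood at a ratio of 1.42 for twice the L, and a rate going as L/(K+L) then put K at 73.8 mM, a reading that carries their scatter. That made the exponent of [L] at the red charge K/(K+L), or 0.425.

| flask | L | Z | time |
|---|---|---|---|
| red | 100 mM | 5.00 mM |  |
| grey | 50.0 mM | 5.00 mM |  |
| teal | 33.0 mM | 10.0 mM | 4.6 h |

- red run (time / h: [J] / mM): 0.18: 10.4; 0.41: 23.3; 0.92: 44.0; 2.1: 70.3; 4.6: 86.5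
- grey run (time / h: [J] / mM): 0.18: 7.3; 0.41: 14.0; 0.92: 25.3; 2.1: 36.7; 4.6: 42.3

(scatter of a reading: 0.5 mM)

- the exponent of [L] in the starting rate at the charge of the red run (at the point where two percent of the L have become J) (one fixed amount of J, the same in the runs compared)
- J in the teal run at 4.6 h, as a share of the L charged

- Overall: L -> J, with Z as catalyst.
- Constant volume, constant temperature.
- Bound and free are read together.
- An order is taken over about fifteen percent of the charge, up and down.

Summed over a run, that rate says that K ln(C/L) + (C − L), with C the L charged and L the L left, equals the top rate per Z times the hours of live Z. In the grey run at the last reading this sum came to 180 mM; I called it the catalyst work W. The red run, on the same Z charge, reached 234 mM, more than the grey run.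

Then I wrote the balance of Z, the smaller charge in the teal run: live Z is the charge minus what is lost. My bet was that Z is lost when two free Z meet, so that extra Z mostly dies sooner, and I gave the teal run the grey W. Counting C − L as the whole teal charge, which overstates it slightly, gave 86.4 %. Your forecast differed, at 97 %, with 0.42 for the exponent, on the ground: “This suggests the catalyst dies, with substrate protecting it”.

The teal run gave 89.3 %, and the exponent came out at 0.43.

    Z + L ⇌ ZL, settled at all times (15.70 M⁻¹)
    ZL ⇌ J + Z (24.26 h⁻¹, 34.85 M⁻¹ h⁻¹)
    2 Z → 2 Lx (148.3 M⁻¹ h⁻¹)
    Z + Xi → Lx

The flask has a back step, J + Z to ZL, with k2 = 34.9 M⁻¹ h⁻¹. Read from the teal result, the same sum gives W = 194 mM, which is 1.08 times the grey W on twice the Z. In the red run, J reached half the charge at 1.11 h, where W stood at 101 mM, which is 43.2 % of the W of its last reading at 4.6 h.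

The data are simulated for substances that don't exist; the scatter is artificial.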